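Ring B is a 1,2,3,5-tetraoxygenated benzene: C2 bears the ring A oxygen, C3 the ring C oxygen, C1 and C5 are OH, C4 and C6 are CH. This pattern fits a cyclobutenone–alkoxyacetylene benzannulation, so ring B is cut at C1–C6 and C4–C5 into ethoxyacetylene (C5, C6) and a four-carbon cyclobutenone (C1–C4) that already carries both aryl ethers. One thermal operation builds the whole ring with its C1 phenol and C5 ether; no C–O coupling is needed at the crowded C2 and C3. The precursor is a 3-(ring C aryloxy)-4-(ring A aryloxy)cyclobut-2-enone, made from an aryloxyketene and an aryl ethynyl ether, with all other hydroxyls as methyl ethers.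

Key step: step 9

Remark: ring B is numbered C1 (OH), C2 (O–ring A), C3 (O–ring C), C4 (H), C5 (OH), C6 (H); rings D and E are the two trioxygenated phenyl groups on ring C. The target has no stereocenter, and the biaryl axes are not stereogenic because rings D and E are symmetrically substituted. ArC stands for the 2,4,6-trimethoxy-3,5-bis(2,4,6-trimethoxyphenyl)phenyl group.

Step 1
Reactants: 1 3,5-dimethoxyphenol; 2 ethyl bromoacetate
Product: 4 2-(3,5-dimethoxyphenoxy)acetic acid, via ethyl ester 3 (not isolated)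
Conditions: K2CO3, acetone, reflux; then NaOH, H2O/MeOH, rt; HCl
Reagents that add atoms: sodium hydroxide, [Na+].[OH-]
Why: Williamson ether synthesis with a primary α-bromo ester under K2CO3 in acetone should favour O- over C-alkylation of the electron-rich phenoxide, and saponification of ester 3 in the same flask delivers the acid.

Step 2
Reactants: 5 2,4,6-trimethoxyphenol
Product: 6 2-(benzyloxy)-1,3,5-trimethoxybenzene
Conditions: BnBr, K2CO3, DMF, rt
Reagents that add atoms: benzyl bromide, BrCc1ccccc1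
Why: Williamson benzylation masks the easily oxidized tetraoxygenated phenol so that bromination and cross-coupling do not lead to quinone formation, and the benzyl group can later be removed by neutral hydrogenolysis.

Step 3
Reactants: 6 2-(benzyloxy)-1,3,5-trimethoxybenzene
Product: 8 1-(benzyloxy)-3,5-dibromo-2,4,6-trimethoxybenzene, via monobromide 7 (not isolated)
Conditions: NBS (2.1 equiv), MeCN, 0 °C to rt
Reagents that add atoms: N-bromosuccinimide, O=C1CCC(=O)N1Br
Why: Electrophilic aromatic bromination should occur twice and only at C3 and C5 of ring C, the sole free positions of the tetraalkoxy ring, each flanked by two methoxy groups and far more nucleophilic than the benzyl phenyl ring.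

Step 4
Reactants: 8 1-(benzyloxy)-3,5-dibromo-2,4,6-trimethoxybenzene; 9 2,4,6-trimethoxyphenylboronic acid
Product: 11 1-(benzyloxy)-2,4,6-trimethoxy-3,5-bis(2,4,6-trimethoxyphenyl)benzene, via monoaryl bromide 10 (not isolated)
Conditions: 9 (4 equiv), Pd(OAc)2, SPhos, K3PO4, toluene/H2O, 100 °C
Reagents that add atoms: none
Why: Double Suzuki–Miyaura coupling, in which the bulky, electron-rich biarylphosphine SPhos is known to carry di-ortho-alkoxy partners through to tetra-ortho-substituted biaryls, excess 9 offsets protodeboronation, and no atropisomers arise because rings D and E are symmetric about their axes.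

Step 5
Reactants: 11 1-(benzyloxy)-2,4,6-trimethoxy-3,5-bis(2,4,6-trimethoxyphenyl)benzene
Product: 12 2,4,6-trimethoxy-3,5-bis(2,4,6-trimethoxyphenyl)phenol (ArC–OH)
Conditions: H2 (1 atm), Pd/C, EtOAc/MeOH, rt
Reagents that add atoms: none
Why: Catalytic hydrogenolysis cleaves only the benzylic C–O bond and leaves the aryl methyl ethers and biaryl bonds untouched.

Step 6
Reactants: 12 ArC–OH; 13 trichloroethylene
Product: 15 (E)-1,2-dichlorovinyl ether ArC–O–CCl=CHCl, via dichloroacetylene 14 (not isolated)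
Conditions: K2CO3, DMF, 70 °C
Reagents that add atoms: none
Why: K2CO3 dehydrochlorinates trichloroethylene to dichloroacetylene 14, to which the phenoxide adds in anti fashion (the established dichlorovinyl ether route to ynol ethers), so the hindered ring C oxygen is bonded to an unhindered sp carbon and not to an arene.

Step 7
Reactants: 15 ArC–O–CCl=CHCl
Product: 18 aryl ethynyl ether ArC–O–C≡CH, via chloroethynyl ether 16 (not isolated), via lithium acetylide 17 (not isolated)
Conditions: n-BuLi (2.5 equiv), THF, −78 °C; MeOH/H2O quench at −78 °C; crude 18 used at once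
Reagents that add atoms: none
Why: n-BuLi effects dehydrochlorination to chloroalkyne 16 and lithium–chlorine exchange to acetylide 17 (the standard conversion of 1,2-dichlorovinyl ethers into ynol ethers), and the cold protic quench gives the terminal ynol ether while returning any aryllithium formed on rings D or E to C–H.

Step 8
Reactants: 4 2-(3,5-dimethoxyphenoxy)acetic acid; 18 ArC–O–C≡CH
Product: 21 racemic 4-(3,5-dimethoxyphenoxy)-3-(ArC-oxy)cyclobut-2-en-1-one, via acid chloride 19 (not isolated), via aryloxyketene 20 (not isolated)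
Conditions: 4 (2.5 equiv), (COCl)2, cat. DMF, CH2Cl2, 0 °C to rt, evaporate; then slow addition to 18 and Et3N, CH2Cl2, 40 °C
Reagents that add atoms: none
Why: Proposed new method: Et3N dehydrochlorinates acid chloride 19 to aryloxyketene 20, whose electrophilic carbonyl carbon is attacked by the oxygen-activated terminal CH carbon of ynol ether 18 in a ketene–alkyne [2+2] cycloaddition, which places the ring C aryloxy group on C3 and the ring A aryloxy group on C4 of the cyclobutenone; the closest known reaction is the [2+2] of aldoketenes with alkyl alkoxyacetylenes to 3-alkoxycyclobutenones, the aryl ynol ether and the aryloxyketene being the untested elements, and the C4 stereocenter forms without control as a racemate that step 9 erases.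

Step 9
Reactants: 21 racemic 4-(3,5-dimethoxyphenoxy)-3-(ArC-oxy)cyclobut-2-en-1-one; 22 ethoxyacetylene
Product: 27 5-ethoxy-2-(3,5-dimethoxyphenoxy)-3-(ArC-oxy)phenol, via vinylketene 23 (not isolated), via vinylcyclobutenone 24 (not isolated), via dienylketene 25 (not isolated), via cyclohexadienone 26 (not isolated)
Conditions: 22 (5 equiv, hexanes solution), toluene, sealed tube, 80 °C then 100 °C; then K2CO3, MeOH, rt
Reagents that add atoms: none
Why: Proposed new method: On heating, 21 should undergo 4π electrocyclic ring opening (the C4 aryloxy donor rotating outward) to vinylketene 23, whose ketene C=C adds ethoxyacetylene in a [2+2] cycloaddition to give vinylcyclobutenone 24; a second 4π opening gives dienylketene 25, which closes to cyclohexadienone 26 and tautomerizes to phenol 27. The closest known reaction is the Danheiser benzannulation of alkyl- and aryl-substituted cyclobutenones with alkoxyacetylenes; untested here are the aryloxy groups on C3 and C4 of the cyclobutenone. Ring B, the only ring formed, closes by thermal disrotatory 6π electrocyclization of 25, which joins the ketene carbon (C1) to C2 after the [2+2] step has made the new bonds C1–C6 and C4–C5. No stereocenter is created in 27, since the sp3 carbons of 21, 24 and 26 are all lost on ring opening or aromatization. The selectivity needed is the orientation of the alkyne in the [2+2] step, and it is secured by the polarization of ethoxyacetylene, whose nucleophilic CH carbon bonds to the electrophilic ketene carbonyl carbon so that OEt ends on C5, meta to the new C1 hydroxyl, while the two aryloxy groups are already fixed on adjacent carbons of 21. Excess alkyne should outrun ketene dimerization, and the K2CO3/MeOH treatment cleaves any ester formed between 27 and a ketene.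

Step 10
Reactants: 27 5-ethoxy-2-(3,5-dimethoxyphenoxy)-3-(ArC-oxy)phenol
Product: 28 4-(3,5-dihydroxyphenoxy)-5-[2,4,6-trihydroxy-3,5-bis(2,4,6-trihydroxyphenyl)phenoxy]benzene-1,3-diol (CNP0228669.0)
Conditions: BBr3 (excess), CH2Cl2, −78 °C to rt; MeOH, then H2O; Sephadex LH-20, argon
Reagents that add atoms: none
Why: BBr3 dealkylation, in which boron coordinates each ether oxygen and bromide attacks the methyl or ethyl carbon, should cleave all twelve alkyl aryl ethers, whereas the two diaryl ether bonds and the biaryl bonds offer no sp3 carbon and should survive; hydrolysis of the aryl borates releases the polyphenol.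

Compound list
1 | 3,5-dimethoxyphenol | COc1cc(O)cc(OC)c1 | starting material
2 | ethyl bromoacetate | CCOC(=O)CBr | starting material
3 | ethyl 2-(3,5-dimethoxyphenoxy)acetate (step 1, not isolated) | CCOC(=O)COc1cc(OC)cc(OC)c1 | intermediate
4 | 2-(3,5-dimethoxyphenoxy)acetic acid | OC(=O)COc1cc(OC)cc(OC)c1 | intermediate
5 | 2,4,6-trimethoxyphenol | COc1cc(OC)c(O)c(OC)c1 | starting material
6 | 2-(benzyloxy)-1,3,5-trimethoxybenzene | c1ccccc1COc1c(OC)cc(OC)cc1OC | intermediate
7 | 1-(benzyloxy)-3-bromo-2,4,6-trimethoxybenzene (step 3, not isolated) | c1ccccc1COc1c(OC)c(Br)c(OC)cc1OC | intermediate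
8 | 1-(benzyloxy)-3,5-dibromo-2,4,6-trimethoxybenzene | c1ccccc1COc1c(OC)c(Br)c(OC)c(Br)c1OC | intermediate
9 | 2,4,6-trimethoxyphenylboronic acid | COc1cc(OC)c(B(O)O)c(OC)c1 | starting material
10 | 1-(benzyloxy)-3-bromo-2,4,6-trimethoxy-5-(2,4,6-trimethoxyphenyl)benzene (step 4, not isolated) | c1ccccc1COc1c(OC)c(Br)c(OC)c(-c2c(OC)cc(OC)cc2OC)c1OC | intermediate
11 | 1-(benzyloxy)-2,4,6-trimethoxy-3,5-bis(2,4,6-trimethoxyphenyl)benzene | c1ccccc1COc1c(OC)c(-c2c(OC)cc(OC)cc2OC)c(OC)c(-c2c(OC)cc(OC)cc2OC)c1OC | intermediate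
12 | 2,4,6-trimethoxy-3,5-bis(2,4,6-trimethoxyphenyl)phenol | Oc1c(OC)c(-c2c(OC)cc(OC)cc2OC)c(OC)c(-c2c(OC)cc(OC)cc2OC)c1OC | intermediate
13 | trichloroethylene | ClC=C(Cl)Cl | starting material
14 | dichloroacetylene (step 6, not isolated) | ClC#CCl | intermediate
15 | 1-{[(E)-1,2-dichloroethenyl]oxy}-2,4,6-trimethoxy-3,5-bis(2,4,6-trimethoxyphenyl)benzene | Cl/C=C(Cl)\Oc1c(OC)c(-c2c(OC)cc(OC)cc2OC)c(OC)c(-c2c(OC)cc(OC)cc2OC)c1OC | intermediate
16 | 1-[(chloroethynyl)oxy]-2,4,6-trimethoxy-3,5-bis(2,4,6-trimethoxyphenyl)benzene (step 7, not isolated) | ClC#COc1c(OC)c(-c2c(OC)cc(OC)cc2OC)c(OC)c(-c2c(OC)cc(OC)cc2OC)c1OC | intermediate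
17 | lithium 2-[2,4,6-trimethoxy-3,5-bis(2,4,6-trimethoxyphenyl)phenoxy]ethynide (step 7, not isolated) | [Li]C#COc1c(OC)c(-c2c(OC)cc(OC)cc2OC)c(OC)c(-c2c(OC)cc(OC)cc2OC)c1OC | intermediate
18 | 1-(ethynyloxy)-2,4,6-trimethoxy-3,5-bis(2,4,6-trimethoxyphenyl)benzene | C#COc1c(OC)c(-c2c(OC)cc(OC)cc2OC)c(OC)c(-c2c(OC)cc(OC)cc2OC)c1OC | intermediate
19 | 2-(3,5-dimethoxyphenoxy)acetyl chloride (step 8, not isolated) | COc1cc(OCC(Cl)=O)cc(OC)c1 | intermediate
20 | 2-(3,5-dimethoxyphenoxy)ethen-1-one, the aryloxyketene (step 8, not isolated) | COc1cc(OC=C=O)cc(OC)c1 | intermediate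
21 | racemic 4-(3,5-dimethoxyphenoxy)-3-[2,4,6-trimethoxy-3,5-bis(2,4,6-trimethoxyphenyl)phenoxy]cyclobut-2-en-1-one | O=C1C=C(Oc2c(OC)c(-c3c(OC)cc(OC)cc3OC)c(OC)c(-c3c(OC)cc(OC)cc3OC)c2OC)C1Oc1cc(OC)cc(OC)c1 | intermediate
22 | ethoxyacetylene | CCOC#C | starting material
23 | (3Z)-4-(3,5-dimethoxyphenoxy)-3-[2,4,6-trimethoxy-3,5-bis(2,4,6-trimethoxyphenyl)phenoxy]buta-1,3-dien-1-one, geometry as expected from outward rotation (step 9, not isolated) | O=C=C/C(Oc1c(OC)c(-c2c(OC)cc(OC)cc2OC)c(OC)c(-c2c(OC)cc(OC)cc2OC)c1OC)=C/Oc1cc(OC)cc(OC)c1 | intermediate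
24 | racemic 3-ethoxy-4-{(Z)-2-(3,5-dimethoxyphenoxy)-1-[2,4,6-trimethoxy-3,5-bis(2,4,6-trimethoxyphenyl)phenoxy]ethenyl}cyclobut-2-en-1-one (step 9, not isolated) | O=C1C=C(OCC)C1/C(Oc1c(OC)c(-c2c(OC)cc(OC)cc2OC)c(OC)c(-c2c(OC)cc(OC)cc2OC)c1OC)=C/Oc1cc(OC)cc(OC)c1 | intermediate
25 | (3E,5Z)-3-ethoxy-6-(3,5-dimethoxyphenoxy)-5-[2,4,6-trimethoxy-3,5-bis(2,4,6-trimethoxyphenyl)phenoxy]hexa-1,3,5-trien-1-one (step 9, not isolated) | O=C=C/C(OCC)=C\C(Oc1c(OC)c(-c2c(OC)cc(OC)cc2OC)c(OC)c(-c2c(OC)cc(OC)cc2OC)c1OC)=C\Oc1cc(OC)cc(OC)c1 | intermediate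
26 | racemic 3-ethoxy-6-(3,5-dimethoxyphenoxy)-5-[2,4,6-trimethoxy-3,5-bis(2,4,6-trimethoxyphenyl)phenoxy]cyclohexa-2,4-dien-1-one (step 9, not isolated) | O=C1C=C(OCC)C=C(Oc2c(OC)c(-c3c(OC)cc(OC)cc3OC)c(OC)c(-c3c(OC)cc(OC)cc3OC)c2OC)C1Oc1cc(OC)cc(OC)c1 | intermediate
27 | 5-ethoxy-2-(3,5-dimethoxyphenoxy)-3-[2,4,6-trimethoxy-3,5-bis(2,4,6-trimethoxyphenyl)phenoxy]phenol | CCOc1cc(O)c(Oc2cc(OC)cc(OC)c2)c(Oc2c(OC)c(-c3c(OC)cc(OC)cc3OC)c(OC)c(-c3c(OC)cc(OC)cc3OC)c2OC)c1 | intermediate
28 | 4-(3,5-dihydroxyphenoxy)-5-[2,4,6-trihydroxy-3,5-bis(2,4,6-trihydroxyphenyl)phenoxy]benzene-1,3-diol (CNP0228669.0) | Oc1cc(O)cc(Oc2c(O)cc(O)cc2Oc2c(O)c(-c3c(O)cc(O)cc3O)c(O)c(-c3c(O)cc(O)cc3O)c2O)c1 | target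

Total step count: 10. Longest linear sequence: 9 steps (steps 2 to 10, from 5 to 28); the ring A branch (step 1) joins at step 8.

Steps most likely to fail

1. Step 9. The vinylketene may be consumed by dimerization or by acylating the product phenol faster than it adds the alkyne, or the ring C aryloxide may be expelled from the vinylogous ester on heating. The fallback builds ring B by known diaryl ether chemistry, sets out from phenol 12 and comes back to the route at target 28. Nucleophilic aromatic substitution of purchased 2-fluoro-4,6-dimethoxybenzaldehyde (O=Cc1c(F)cc(OC)cc1OC) by the phenoxide of 12 (K2CO3, DMSO, 120 °C), the formyl group activating the ortho fluorine, should give 4,6-dimethoxy-2-(ArC-oxy)benzaldehyde F1. Baeyer–Villiger oxidation with mCPBA (NaHCO3, CH2Cl2, 0 °C) should give aryl formate F2, and methanolysis (K2CO3, MeOH) should give 4,6-dimethoxy-2-(ArC-oxy)phenol F3, whose hydroxyl sits on the future C2 of ring B. Ullmann coupling of F3 with purchased 1-iodo-3,5-dimethoxybenzene (COc1cc(I)cc(OC)c1; CuI, picolinic acid, K3PO4, DMSO, 90 °C, argon) should give the fully methylated pentaaryl ether F4. BBr3 under the conditions of step 10 then gives 28.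

2. Step 8. The aryloxyketene may dimerize, or the terminal ynol ether may polymerize or add HCl, before the cycloaddition takes place, because the aryl ynol ether is hindered and less nucleophilic than its alkyl counterparts. The fallback again uses known copper-mediated ether formation with a different ring B building block and bond order, sets out from phenol 12 and comes back at target 28. Chan–Lam coupling of purchased 5-bromovanillin (COc1cc(C=O)cc(Br)c1O) with purchased 3,5-dimethoxyphenylboronic acid (COc1cc(OC)cc(B(O)O)c1; catalytic Cu(OAc)2, pyridine, 4 Å sieves, CH2Cl2, air) should give 3-bromo-4-(3,5-dimethoxyphenoxy)-5-methoxybenzaldehyde F5. Ullmann coupling of F5 with 12 (CuI, picolinic acid, K3PO4, DMSO, 100 °C) should give 4-(3,5-dimethoxyphenoxy)-3-methoxy-5-(ArC-oxy)benzaldehyde F6. Baeyer–Villiger oxidation (mCPBA, NaHCO3, CH2Cl2, 0 °C) should give aryl formate F7, and methanolysis (K2CO3, MeOH) should give 4-(3,5-dimethoxyphenoxy)-3-methoxy-5-(ArC-oxy)phenol F8, which is ring B with C5–OH and C1–OMe. BBr3 as in step 10 gives 28.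

3. Step 4. Protodeboronation of the di-ortho-methoxy boronic acid may outrun transmetalation at the doubly ortho-substituted palladium centre, so that coupling stalls at the monoaryl stage. The fallback is a Negishi coupling, sets out from dibromide 8 and comes back at 11. Purchased 1,3,5-trimethoxybenzene (COc1cc(OC)cc(OC)c1) is lithiated between two methoxy groups (n-BuLi, THF, 0 °C to rt) to (2,4,6-trimethoxyphenyl)lithium F9. Transmetalation with ZnCl2 gives (2,4,6-trimethoxyphenyl)zinc chloride F10, which is coupled with 8 (Pd2(dba)3, RuPhos, THF, 70 °C) to give 11.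

Further compounds
F1 | step 9 | 4,6-dimethoxy-2-[2,4,6-trimethoxy-3,5-bis(2,4,6-trimethoxyphenyl)phenoxy]benzaldehyde | O=Cc1c(OC)cc(OC)cc1Oc1c(OC)c(-c2c(OC)cc(OC)cc2OC)c(OC)c(-c2c(OC)cc(OC)cc2OC)c1OC
F2 | step 9 | 4,6-dimethoxy-2-[2,4,6-trimethoxy-3,5-bis(2,4,6-trimethoxyphenyl)phenoxy]phenyl formate | O=COc1c(OC)cc(OC)cc1Oc1c(OC)c(-c2c(OC)cc(OC)cc2OC)c(OC)c(-c2c(OC)cc(OC)cc2OC)c1OC
F3 | step 9 | 4,6-dimethoxy-2-[2,4,6-trimethoxy-3,5-bis(2,4,6-trimethoxyphenyl)phenoxy]phenol | Oc1c(OC)cc(OC)cc1Oc1c(OC)c(-c2c(OC)cc(OC)cc2OC)c(OC)c(-c2c(OC)cc(OC)cc2OC)c1OC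
F4 | step 9 | 2-(3,5-dimethoxyphenoxy)-1,5-dimethoxy-3-[2,4,6-trimethoxy-3,5-bis(2,4,6-trimethoxyphenyl)phenoxy]benzene | COc1cc(OC)cc(Oc2c(OC)cc(OC)cc2Oc2c(OC)c(-c3c(OC)cc(OC)cc3OC)c(OC)c(-c3c(OC)cc(OC)cc3OC)c2OC)c1
F5 | step 8 | 3-bromo-4-(3,5-dimethoxyphenoxy)-5-methoxybenzaldehyde | COc1cc(C=O)cc(Br)c1Oc1cc(OC)cc(OC)c1
F6 | step 8 | 4-(3,5-dimethoxyphenoxy)-3-methoxy-5-[2,4,6-trimethoxy-3,5-bis(2,4,6-trimethoxyphenyl)phenoxy]benzaldehyde | COc1cc(C=O)cc(Oc2c(OC)c(-c3c(OC)cc(OC)cc3OC)c(OC)c(-c3c(OC)cc(OC)cc3OC)c2OC)c1Oc1cc(OC)cc(OC)c1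
F7 | step 8 | 4-(3,5-dimethoxyphenoxy)-3-methoxy-5-[2,4,6-trimethoxy-3,5-bis(2,4,6-trimethoxyphenyl)phenoxy]phenyl formate | COc1cc(OC=O)cc(Oc2c(OC)c(-c3c(OC)cc(OC)cc3OC)c(OC)c(-c3c(OC)cc(OC)cc3OC)c2OC)c1Oc1cc(OC)cc(OC)c1
F8 | step 8 | 4-(3,5-dimethoxyphenoxy)-3-methoxy-5-[2,4,6-trimethoxy-3,5-bis(2,4,6-trimethoxyphenyl)phenoxy]phenol | COc1cc(O)cc(Oc2c(OC)c(-c3c(OC)cc(OC)cc3OC)c(OC)c(-c3c(OC)cc(OC)cc3OC)c2OC)c1Oc1cc(OC)cc(OC)c1
F9 | step 4 | (2,4,6-trimethoxyphenyl)lithium | [Li]c1c(OC)cc(OC)cc1OC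
F10 | step 4 | (2,4,6-trimethoxyphenyl)zinc chloride | Cl[Zn]c1c(OC)cc(OC)cc1OC
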